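**Retrosynthetic overview**

1. Names used: ring A is the resorcinol ring fused only to the seven-membered ring; ring B is the benzo ring of the western dihydrobenzofuran (furan C2, C3); Ca is the seven-ring carbon bearing the 4-hydroxyphenyl group; Cb is its neighbour bearing ring C (the ring that carries the stilbene); rings D and E are the eastern benzofuran benzo ring and its 3-aryl group.
2. Last disconnections: ten methyl ethers (BBr3) and the E-stilbene, made by Heck coupling of a western ring C aryl chloride with an eastern 4-vinyl-trans-2,3-diaryl-2,3-dihydrobenzofuran; the eastern furan ring comes from an ortho-quinone methide/sulfonium ylide [4+1] annulation.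
3. Western half: the cis Ca–H/Cb–H pair comes from ionic hydrogenation of a ring-embedded tetraaryl alkene, whose Ca aryl group comes from enol triflate/Suzuki chemistry on a seven-membered ketone (Ca=O).
4. Key disconnection: the seven-membered ring is opened at ring B C4–Cb and at ring A–furan C3, a formal (4+3) back to a flat 4-iodo-2-arylbenzofuran and an acyclic ortho-bromoaryl benzyl ketone. The enabling feature is that furan C3 and benzo C4 of ring B are 1,3-related, so a C4 halide plus the aromatic furan C2=C3 bond is a three-carbon unit whose syn aryl/H addition product is the trans-2,3-dihydrofuran of the target; Ca, lying between ring A and Cb, can be a carbonyl that acidifies Cb–H and holds the ring A ortho bromide four atoms from Cb.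
5. Ring order: western benzofuran (intramolecular Wittig), then seven-membered ring with dearomatised furan (key step), then eastern dihydrofuran ([4+1]), then union and deprotection.

Key step: step 8

Assumption: the (1R,4R,5R)-sulfide in steps 14 and 15 is taken to give the eastern (3S) furan centre; if the sense proves opposite, the mirror-image sulfide is used without other change. The BINAP enantiomer in step 8 is chosen to deliver the western (3S) furan centre.

**Route**

Step 1
Reactants: 1 2-bromo-4,6-dimethoxybenzaldehyde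
Product: 2 2-bromo-6-hydroxy-4-methoxybenzaldehyde
Conditions: BCl3, CH2Cl2, −78 to 0 °C; then H2O
Reagents that add atoms: none
Why: BCl3 chelates the aldehyde oxygen and cleaves only the ortho methyl ether (chelation-controlled Lewis acid demethylation).

Step 2
Reactants: 2 2-bromo-6-hydroxy-4-methoxybenzaldehyde
Product: 3 3-bromo-2-(hydroxymethyl)-5-methoxyphenol
Conditions: NaBH4, MeOH, 0 °C
Reagents that add atoms: none
Why: Borohydride reduction of the aldehyde to the benzylic alcohol.

Step 3
Reactants: 3 3-bromo-2-(hydroxymethyl)-5-methoxyphenol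
Product: 4 (2-bromo-6-hydroxy-4-methoxybenzyl)triphenylphosphonium bromide
Conditions: PPh3·HBr, MeCN, reflux
Reagents that add atoms: triphenylphosphine hydrobromide [Br-].[PH+](c1ccccc1)(c1ccccc1)c1ccccc1
Why: The ortho-hydroxybenzylic alcohol ionises under HBr and is captured by the phosphine (standard phosphonium salt formation).

Step 4
Reactants: 4 (2-bromo-6-hydroxy-4-methoxybenzyl)triphenylphosphonium bromide; 5 4-methoxybenzoyl chloride
Product: 7 4-bromo-6-methoxy-2-(4-methoxyphenyl)benzofuran, via acyloxy ylide 6 (not isolated)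
Conditions: Et3N, toluene, reflux
Reagents that add atoms: none
Why: O-acylation of the phenol, ylide formation and intramolecular Wittig olefination of the ester carbonyl close the furan ring (intramolecular Wittig benzofuran synthesis).

Step 5
Reactants: 7 4-bromo-6-methoxy-2-(4-methoxyphenyl)benzofuran
Product: 8 4-iodo-6-methoxy-2-(4-methoxyphenyl)benzofuran
Conditions: CuI (cat.), NaI, trans-N,N′-dimethylcyclohexane-1,2-diamine, dioxane, 110 °C
Reagents that add atoms: sodium iodide [Na+].[I-]
Why: Copper-catalysed aromatic Finkelstein exchange gives the aryl iodide needed for selective oxidative addition in step 8.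

Step 6
Reactants: 9 5-chloro-2-methoxybenzyl chloride; 1 2-bromo-4,6-dimethoxybenzaldehyde
Product: 11 1-(2-bromo-4,6-dimethoxyphenyl)-2-(5-chloro-2-methoxyphenyl)ethan-1-ol (racemic), via benzylmagnesium chloride 10 (not isolated)
Conditions: Mg, THF, 0 °C; then 1, −20 to 0 °C; aq NH4Cl
Reagents that add atoms: none
Why: Grignard addition of the benzylic organomagnesium to the aldehyde, with both aryl halides inert at low temperature; the racemic carbinol centre is removed in step 7.

Step 7
Reactants: 11 1-(2-bromo-4,6-dimethoxyphenyl)-2-(5-chloro-2-methoxyphenyl)ethan-1-ol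
Product: 12 1-(2-bromo-4,6-dimethoxyphenyl)-2-(5-chloro-2-methoxyphenyl)ethan-1-one
Conditions: Dess–Martin periodinane, CH2Cl2, rt
Reagents that add atoms: none
Why: Dess–Martin oxidation of the secondary benzylic alcohol to the aryl benzyl ketone under neutral conditions.

Step 8
Reactants: 8 4-iodo-6-methoxy-2-(4-methoxyphenyl)benzofuran; 12 1-(2-bromo-4,6-dimethoxyphenyl)-2-(5-chloro-2-methoxyphenyl)ethan-1-one
Product: 14 western seven-ring ketone (2S,3S; Ca=O; Cb epimers), via triaryl ketone 13 (not isolated)
Conditions: Pd2(dba)3 (cat.), BINAP (cat., handedness selected for (2S,3S)-14), NaOtBu (2.1 equiv), dioxane, 70 °C; then HCO2Na, MeOH, 100 °C; AcOH quench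
Reagents that add atoms: none
Why: Proposed new method: zerovalent palladium should first insert into the C4–I bond of 8 and arylate the sodium enolate of 12 (Buchwald–Hartwig ketone α-arylation, forming ring B C4–Cb), then insert into the ring A C–Br bond of 13, whose arylpalladium adds syn across the furan C2=C3 bond (forming ring A–C3) to leave a benzylic C2–palladium species with no syn β-hydrogen, which formate reduces with retention. The closest known reactions are the ketone α-arylation and the intramolecular asymmetric dearomative reductive Heck reaction of indoles and benzofurans; they have not been run in tandem, nor through a seven-membered ring from C4. The seven-membered ring closes by 7-exo-trig carbopalladation, and the furan ring is not formed but dearomatised. C3 is set by enantiofacial selection under BINAP and C2 follows from syn aryl/H delivery, which places the two aryl groups trans; Cb is an epimerisable α-carbon that is made planar in step 9. The step needs oxidative addition in the order iodide, bromide, chloride, which the halogen identity, the enolate-deactivated bromoarene and the bisphosphine ligand should secure. It also needs insertion into the furan bond before C–H arylation or debromination, which the electron-rich furan π-bond held within reach, the absence of carbonate or pivalate and the late addition of formate should secure.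

Step 9
Reactants: 14 western seven-ring ketone
Product: 15 western enol triflate (2S,3S; Ca(OTf)=Cb)
Conditions: KN(SiMe3)2, THF, −78 °C; then PhNTf2, −78 to 0 °C
Reagents that add atoms: N-phenylbis(trifluoromethanesulfonimide) FC(F)(F)S(=O)(=O)N(c1ccccc1)S(=O)(=O)C(F)(F)F
Why: The doubly benzylic α-proton at Cb is removed selectively and the enolate is O-sulfonylated (enol triflate formation), which also erases the epimer mixture at Cb.

Step 10
Reactants: 15 western enol triflate; 16 4-methoxyphenylboronic acid
Product: 17 western tetraaryl alkene (2S,3S; Ca=Cb)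
Conditions: Pd(PPh3)4 (cat.), K3PO4, dioxane/H2O, 90 °C
Reagents that add atoms: none
Why: Suzuki–Miyaura coupling of the enol triflate puts the 4-methoxyphenyl group on Ca, and this catalyst should not insert into the electron-rich aryl chloride.

Step 11
Reactants: 17 western tetraaryl alkene
Product: 18 western chloride (Ca S, Cb S, 2S, 3S)
Conditions: Et3SiH, CF3CO2H, CH2Cl2, −20 to 0 °C
Reagents that add atoms: none
Why: Ionic hydrogenation: protonation at Cb gives the Ca cation stabilised by the 4-methoxyphenyl group and ring A, which the silane reduces; proton and hydride should both arrive on the convex face of the tub-shaped ring, opposite the pseudo-axial furan C3–H (the hydride also anti to ring C), giving cis Ca–H/Cb–H.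

Step 12
Reactants: 19 1-bromo-3,5-dimethoxybenzene; 2 2-bromo-6-hydroxy-4-methoxybenzaldehyde
Product: 21 3-bromo-2-[(3,5-dimethoxyphenyl)(hydroxy)methyl]-5-methoxyphenol (racemic), via arylmagnesium bromide 20 (not isolated)
Conditions: Mg, THF; then 2 (0.43 equiv), 0 °C to rt; aq NH4Cl
Reagents that add atoms: none
Why: Grignard addition to the salicylaldehyde after the first equivalent deprotonates the phenol; the racemic carbinol centre is removed in step 15.

Step 13
Reactants: 21 3-bromo-2-[(3,5-dimethoxyphenyl)(hydroxy)methyl]-5-methoxyphenol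
Product: 22 3-bromo-2-[(3,5-dimethoxyphenyl)(4-methylbenzenesulfonyl)methyl]-5-methoxyphenol (racemic)
Conditions: p-TolSO2Na, HCO2H/H2O, rt
Reagents that add atoms: sodium p-toluenesulfinate [Na+].[O-]S(=O)c1ccc(C)cc1
Why: Acid-promoted ionisation of the ortho-hydroxybenzhydrol and S-alkylation of the sulfinate give the sulfone, a base-triggered ortho-quinone methide precursor.

Step 14
Reactants: 23 (1R,4R,5R)-isothiocineole; 24 4-methoxybenzyl bromide
Product: 25 S-(4-methoxybenzyl)isothiocineolium triflate
Conditions: LiOSO2CF3, CH2Cl2/H2O, rt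
Reagents that add atoms: lithium trifluoromethanesulfonate [Li+].[O-]S(=O)(=O)C(F)(F)F
Why: S-alkylation of the chiral sulfide by the benzylic bromide with anion metathesis gives the sulfonium triflate.

Step 15
Reactants: 22 3-bromo-2-[(3,5-dimethoxyphenyl)(4-methylbenzenesulfonyl)methyl]-5-methoxyphenol; 25 S-(4-methoxybenzyl)isothiocineolium triflate
Product: 29 (2S,3S)-4-bromo-3-(3,5-dimethoxyphenyl)-6-methoxy-2-(4-methoxyphenyl)-2,3-dihydrobenzofuran, via ortho-quinone methide 26 (not isolated), via sulfonium ylide 27 (not isolated), via betaine 28 (not isolated)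
Conditions: Cs2CO3, CH2Cl2, −20 °C to rt
Reagents that add atoms: none
Why: Base releases the ortho-quinone methide and the ylide, and conjugate addition followed by SN2 ring closure ([4+1] annulation of a sulfur ylide with an ortho-quinone methide) gives the trans-dihydrobenzofuran; the chiral sulfonium controls the ylide face and the anti betaine sets the (3S) centre.

Step 16
Reactants: 29 (2S,3S)-4-bromo-3-(3,5-dimethoxyphenyl)-6-methoxy-2-(4-methoxyphenyl)-2,3-dihydrobenzofuran
Product: 30 (2S,3S)-3-(3,5-dimethoxyphenyl)-6-methoxy-2-(4-methoxyphenyl)-4-vinyl-2,3-dihydrobenzofuran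
Conditions: vinylboronic acid pinacol ester, Pd(dppf)Cl2 (cat.), K3PO4, dioxane/H2O, 90 °C
Reagents that add atoms: vinylboronic acid pinacol ester C=CB1OC(C)(C)C(C)(C)O1
Why: Suzuki–Miyaura vinylation of the aryl bromide.

Step 17
Reactants: 18 western chloride; 30 (2S,3S)-3-(3,5-dimethoxyphenyl)-6-methoxy-2-(4-methoxyphenyl)-4-vinyl-2,3-dihydrobenzofuran
Product: 31 decamethyl ether of the target
Conditions: Pd2(dba)3 (cat.), P(t-Bu)3·HBF4 (cat.), Cy2NMe, dioxane, 110 °C
Reagents that add atoms: none
Why: Mizoroki–Heck coupling of the electron-rich aryl chloride with the styrene under a bulky trialkylphosphine catalyst should give the (E)-stilbene by syn insertion and syn β-hydride elimination.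

Step 18
Reactants: 31 decamethyl ether of the target
Product: 32 CNP0266373.2 (target)
Conditions: BBr3 (excess), CH2Cl2, −78 °C to rt; then ice/H2O
Reagents that add atoms: none
Why: Tenfold Lewis acid demethylation with BBr3 frees all phenols, and the trans-dihydrofurans are the thermodynamic isomers should either C2–O bond ionise reversibly.

**Compound list**

1 | 2-bromo-4,6-dimethoxybenzaldehyde | O=Cc1c(Br)cc(OC)cc1OC | starting material
2 | 2-bromo-6-hydroxy-4-methoxybenzaldehyde | O=Cc1c(Br)cc(OC)cc1O | intermediate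
3 | 3-bromo-2-(hydroxymethyl)-5-methoxyphenol | OCc1c(Br)cc(OC)cc1O | intermediate
4 | (2-bromo-6-hydroxy-4-methoxybenzyl)triphenylphosphonium bromide | Oc1cc(OC)cc(Br)c1C[P+](c1ccccc1)(c1ccccc1)c1ccccc1.[Br-] | intermediate
5 | 4-methoxybenzoyl chloride | COc1ccc(cc1)C(Cl)=O | starting material
6 | acyloxy ylide: 3-bromo-5-methoxy-2-[(triphenylphosphoranylidene)methyl]phenyl 4-methoxybenzoate | COc1ccc(cc1)C(=O)Oc1cc(OC)cc(Br)c1C=P(c1ccccc1)(c1ccccc1)c1ccccc1 | intermediate (not isolated)
7 | 4-bromo-6-methoxy-2-(4-methoxyphenyl)benzofuran | COc1ccc(-c2cc3c(Br)cc(OC)cc3o2)cc1 | intermediate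
8 | 4-iodo-6-methoxy-2-(4-methoxyphenyl)benzofuran | COc1ccc(-c2cc3c(I)cc(OC)cc3o2)cc1 | intermediate
9 | 5-chloro-2-methoxybenzyl chloride | COc1ccc(Cl)cc1CCl | starting material
10 | (5-chloro-2-methoxybenzyl)magnesium chloride | COc1ccc(Cl)cc1C[Mg]Cl | intermediate (not isolated)
11 | 1-(2-bromo-4,6-dimethoxyphenyl)-2-(5-chloro-2-methoxyphenyl)ethan-1-ol, racemic | COc1ccc(Cl)cc1CC(O)c1c(Br)cc(OC)cc1OC | intermediate
12 | 1-(2-bromo-4,6-dimethoxyphenyl)-2-(5-chloro-2-methoxyphenyl)ethan-1-one | COc1ccc(Cl)cc1CC(=O)c1c(Br)cc(OC)cc1OC | intermediate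
13 | triaryl ketone: 1-(2-bromo-4,6-dimethoxyphenyl)-2-(5-chloro-2-methoxyphenyl)-2-[6-methoxy-2-(4-methoxyphenyl)benzofuran-4-yl]ethan-1-one (sodium enolate in the flask) | COc1ccc(Cl)cc1C(C(=O)c1c(Br)cc(OC)cc1OC)c1cc(OC)cc2oc(-c3ccc(OC)cc3)cc12 | intermediate (not isolated)
14 | western seven-ring ketone: (2S,3S)-6-methoxy-2-(4-methoxyphenyl)-2,3-dihydrobenzofuran bridged from C3 to C4 by 3,5-dimethoxy-1,2-phenylene (its C1 on furan C3)–C(=O) (Ca)–CH(5-chloro-2-methoxyphenyl) (Cb, on C4; epimer mixture) | O=C1c2c(OC)cc(OC)cc2[C@H]2c3c(cc(OC)cc3C1c1cc(Cl)ccc1OC)O[C@@H]2c1ccc(OC)cc1 | intermediate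
15 | western enol triflate: as 14 with Ca(OSO2CF3)=Cb | FC(F)(F)S(=O)(=O)OC=1c2c(OC)cc(OC)cc2[C@H]2c3c(cc(OC)cc3C=1c1cc(Cl)ccc1OC)O[C@@H]2c1ccc(OC)cc1 | intermediate
16 | 4-methoxyphenylboronic acid | COc1ccc(cc1)B(O)O | starting material
17 | western tetraaryl alkene: as 15 with 4-methoxyphenyl on Ca in place of the triflate | COc1ccc(cc1)C=1c2c(OC)cc(OC)cc2[C@H]2c3c(cc(OC)cc3C=1c1cc(Cl)ccc1OC)O[C@@H]2c1ccc(OC)cc1 | intermediate
18 | western chloride: as 17 with Ca(S)–H and Cb(S)–H, both cis to each other and trans to furan C3–H | COc1ccc([C@H]2c3c(OC)cc(OC)cc3[C@H]3c4c(cc(OC)cc4[C@H]2c2cc(Cl)ccc2OC)O[C@@H]3c2ccc(OC)cc2)cc1 | intermediate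
19 | 1-bromo-3,5-dimethoxybenzene | COc1cc(Br)cc(OC)c1 | starting material
20 | (3,5-dimethoxyphenyl)magnesium bromide | COc1cc([Mg]Br)cc(OC)c1 | intermediate (not isolated)
21 | 3-bromo-2-[(3,5-dimethoxyphenyl)(hydroxy)methyl]-5-methoxyphenol, racemic | COc1cc(cc(OC)c1)C(O)c1c(O)cc(OC)cc1Br | intermediate
22 | 3-bromo-2-[(3,5-dimethoxyphenyl)(4-methylbenzenesulfonyl)methyl]-5-methoxyphenol, racemic | COc1cc(cc(OC)c1)C(c1c(O)cc(OC)cc1Br)S(=O)(=O)c1ccc(C)cc1 | intermediate
23 | (1R,4R,5R)-isothiocineole (4,7,7-trimethyl-6-thiabicyclo[3.2.1]octane) | C[C@@H]1CC[C@@H]2C[C@H]1SC2(C)C | starting material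
24 | 4-methoxybenzyl bromide | COc1ccc(CBr)cc1 | starting material
25 | S-(4-methoxybenzyl)-(1R,4R,5R)-isothiocineolium triflate | C[C@@H]1CC[C@@H]2C[C@H]1[S+](Cc1ccc(OC)cc1)C2(C)C.[O-]S(=O)(=O)C(F)(F)F | intermediate
26 | ortho-quinone methide: 3-bromo-6-[(3,5-dimethoxyphenyl)methylidene]-5-methoxycyclohexa-2,4-dien-1-one | O=C1C=C(OC)C=C(Br)C1=Cc1cc(OC)cc(OC)c1 | intermediate (not isolated)
27 | sulfonium ylide of 25 | C[C@@H]1CC[C@@H]2C[C@H]1[S+]([CH-]c1ccc(OC)cc1)C2(C)C | intermediate (not isolated)
28 | betaine (phenoxide/sulfonium adduct of 26 and 27) | C[C@@H]1CC[C@@H]2C[C@H]1[S+](C(c1ccc(OC)cc1)C(c1cc(OC)cc(OC)c1)c1c([O-])cc(OC)cc1Br)C2(C)C | intermediate (not isolated)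
29 | (2S,3S)-4-bromo-3-(3,5-dimethoxyphenyl)-6-methoxy-2-(4-methoxyphenyl)-2,3-dihydrobenzofuran | Brc1cc(OC)cc2c1[C@H](c1cc(OC)cc(OC)c1)[C@@H](c1ccc(OC)cc1)O2 | intermediate
30 | (2S,3S)-3-(3,5-dimethoxyphenyl)-6-methoxy-2-(4-methoxyphenyl)-4-vinyl-2,3-dihydrobenzofuran | C=Cc1cc(OC)cc2c1[C@H](c1cc(OC)cc(OC)c1)[C@@H](c1ccc(OC)cc1)O2 | intermediate
31 | decamethyl ether of the target (all ten phenols as OMe, E-stilbene) | COc1ccc([C@H]2c3c(OC)cc(OC)cc3[C@H]3c4c(cc(OC)cc4[C@H]2c2cc(/C=C/c4cc(OC)cc5c4[C@H](c4cc(OC)cc(OC)c4)[C@@H](c4ccc(OC)cc4)O5)ccc2OC)O[C@@H]3c2ccc(OC)cc2)cc1 | intermediate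
32 | CNP0266373.2 | Oc1ccc([C@H]2c3c(O)cc(O)cc3[C@H]3c4c(cc(O)cc4[C@H]2c2cc(/C=C/c4cc(O)cc5c4[C@H](c4cc(O)cc(O)c4)[C@@H](c4ccc(O)cc4)O5)ccc2O)O[C@@H]3c2ccc(O)cc2)cc1 | target

**Step count**

Total steps: 18. Longest linear sequence: 11 steps (1, 2, 3, 4, 5, 8, 9, 10, 11, 17, 18).

**Steps most likely to fail**

Step 8 (proposed new method). What may go wrong: oxidative addition at the bromoarene before the iodide is consumed, reductive debromination before ring closure, C–H arylation of a neighbouring benzo ring instead of insertion into the furan bond, or weak enantiofacial control in a seven-membered closure. The fallback uses known chemistry, sets out from 8 and 12 and returns at 18. The ketone α-arylation is run alone (Pd2(dba)3, racemic BINAP, NaOtBu, 70 °C) and triaryl ketone 13 is isolated. The ring is then closed without dearomatisation by palladium-catalysed intramolecular direct C–H arylation at benzofuran C3 (Pd(OAc)2, PCy3·HBF4, K2CO3, pivalic acid, DMA, 120 °C) to give the flat benzofuran-fused ketone F1. Enol triflate formation as in step 9 gives the benzofuran enol triflate F2, and Suzuki coupling with 16 as in step 10 gives the benzofuran tetraaryl alkene F3. Twofold ionic hydrogenation (Et3SiH, CF3CO2H) should reduce the alkene and the furan C2=C3 bond to the trans-dihydrofuran, giving the racemate of 18 F4, which is resolved by preparative chromatography on a chiral stationary phase to 18.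

Step 11. What may go wrong: proton and hydride delivery to the wrong alkene face, or acid cleavage of the benzylic furan C2–O bond followed by silane reduction of the opened cation. The fallback sets out from 14 and returns at 18. Ketone 14 is equilibrated at Cb with DBU (ring C pseudo-axial, away from the peri hydrogen of ring B) and treated with 4-MeOC6H4Li/CeCl3 in THF at −78 °C (organocerium 1,2-addition) to give the tertiary alcohol F5. Ionisation with BF3·OEt2 in the presence of Et3SiH at −78 °C should then reduce the Ca cation anti to ring C and give 18, without protonating an alkene and under acid too weak to open the furan.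

Step 18. What may go wrong: incomplete cleavage of ten ethers, and acid-induced cyclisation of the electron-rich stilbene onto ring E or hydrobromination during long exposure to BBr3. The fallback sets out from 18 and 29 and returns at 32; it removes the methyl ethers before the stilbene exists. BBr3 converts 18 into the hexaphenol chloride F6 and 29 into the tetraphenol bromide F8. Acetylation (Ac2O, pyridine) gives the hexaacetate chloride F7 and the tetraacetate bromide F9. Stille vinylation of F9 (Bu3SnCH=CH2, Pd(PPh3)4, toluene, 100 °C) gives the tetraacetate styrene F10. Heck coupling of F7 with F10 under the conditions of step 17 gives the decaacetate F11, and mild methanolysis (K2CO3, MeOH, 0 °C) releases 32.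

Further compounds
F1 | step 8 | flat benzofuran-fused ketone (aromatic furan analogue of 14) | O=C1C(c2cc(Cl)ccc2OC)c2cc(OC)cc3oc(-c4ccc(OC)cc4)c(c23)-c2cc(OC)cc(OC)c12
F2 | step 8 | benzofuran enol triflate (aromatic furan analogue of 15) | FC(F)(F)S(=O)(=O)OC1=C(c2cc(Cl)ccc2OC)c2cc(OC)cc3oc(-c4ccc(OC)cc4)c(c23)-c2cc(OC)cc(OC)c12
F3 | step 8 | benzofuran tetraaryl alkene (aromatic furan analogue of 17) | COc1ccc(cc1)C1=C(c2cc(Cl)ccc2OC)c2cc(OC)cc3oc(-c4ccc(OC)cc4)c(c23)-c2cc(OC)cc(OC)c12
F4 | step 8 | racemate of 18 (relative configuration as in 18) | COc1ccc(C2c3c(OC)cc(OC)cc3C3c4c(cc(OC)cc4C2c2cc(Cl)ccc2OC)OC3c2ccc(OC)cc2)cc1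
F5 | step 11 | tertiary alcohol from 14 (Ca bearing OH and 4-methoxyphenyl; Cb as in 18) | COc1ccc(cc1)C1(O)c2c(OC)cc(OC)cc2[C@H]2c3c(cc(OC)cc3[C@H]1c1cc(Cl)ccc1OC)O[C@@H]2c1ccc(OC)cc1
F6 | step 18 | hexaphenol chloride (18 with all OMe as OH) | Oc1ccc([C@H]2c3c(O)cc(O)cc3[C@H]3c4c(cc(O)cc4[C@H]2c2cc(Cl)ccc2O)O[C@@H]3c2ccc(O)cc2)cc1
F7 | step 18 | hexaacetate chloride | CC(=O)Oc1ccc([C@H]2c3c(OC(C)=O)cc(OC(C)=O)cc3[C@H]3c4c(cc(OC(C)=O)cc4[C@H]2c2cc(Cl)ccc2OC(C)=O)O[C@@H]3c2ccc(OC(C)=O)cc2)cc1
F8 | step 18 | tetraphenol bromide (29 with all OMe as OH) | Brc1cc(O)cc2c1[C@H](c1cc(O)cc(O)c1)[C@@H](c1ccc(O)cc1)O2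
F9 | step 18 | tetraacetate bromide | Brc1cc(OC(C)=O)cc2c1[C@H](c1cc(OC(C)=O)cc(OC(C)=O)c1)[C@@H](c1ccc(OC(C)=O)cc1)O2
F10 | step 18 | tetraacetate styrene | C=Cc1cc(OC(C)=O)cc2c1[C@H](c1cc(OC(C)=O)cc(OC(C)=O)c1)[C@@H](c1ccc(OC(C)=O)cc1)O2
F11 | step 18 | decaacetate of the target | CC(=O)Oc1ccc([C@H]2c3c(OC(C)=O)cc(OC(C)=O)cc3[C@H]3c4c(cc(OC(C)=O)cc4[C@H]2c2cc(/C=C/c4cc(OC(C)=O)cc5c4[C@H](c4cc(OC(C)=O)cc(OC(C)=O)c4)[C@@H](c4ccc(OC(C)=O)cc4)O5)ccc2OC(C)=O)O[C@@H]3c2ccc(OC(C)=O)cc2)cc1
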